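**Retrosynthetic overview**

1. C14 is added last by methylenation of a C7 ketone. Before that, ring B is uncovered from a 2-chlorocyclopropane by HBr, which breaks the cross-ring C1–C3 bond (H to C1, Br to C3 with inversion).
2. The cyclopropane comes from a carbenoid at C1 (aldehyde tosylhydrazone on the quaternary C6) adding to an (E)-C2=C3 chloroalkene held on C6 through C5–C4. This one event closes the six-membered perimeter of ring B at C1–C2 and makes the temporary C1–C3 bond.
3. Enabling feature: in ring B, C1 and the C3 bromine are anti across C2–C3 and the C2 chlorine is trans to C4 (Cl and Br equatorial, C15 methyl axial). This is the imprint of an anti addition of C1 and bromide to an (E)-chloroalkene. C6 is quaternary, so a carbenoid at C1 has no neighbouring hydrogen.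
4. Ring A, with C6 and C10, is made first by solvolytic bromonium cyclization (C6–C11) of an enantioenriched C10/C11 bromochloride onto a β-keto ester enol. The precursor is assembled from methyl acetoacetate, a C2–C5 chloroalkenyl iodide and a prenol-derived bromochloro triflate.
5. Ring order: ring A, then the cyclopropane with the ring B perimeter, then ring B proper by C1–C3 cleavage.

Key step: step 11

Remark on numbering: chamigrane numbering is used (ring B = C1–C6, C6 spiro, ring A = C6–C11; C2 bears Cl, C3 bears Br and the C15 methyl, C7 bears the C14 methylene, C10 bears Br, C11 bears methyls C12 and C13).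

Assumption: in step 4 the enantiomer of the chiral Schiff-base ligand that delivers the (R)-bromochloride from prenol is used.

**Route**

Step 1
Reactants: 1 but-3-yn-1-ol
Product: 3 (E)-4-chloro-3-methylbut-3-en-1-ol, via alkenylalane 2 (not isolated)
Conditions: AlMe3 (3 equiv), Cp2ZrCl2 (25 mol%), CH2Cl2, 0 → 23 °C; then NCS, THF, −30 → 0 °C; aq. HCl
Reagents that add atoms: trimethylaluminium C[Al](C)C; N-chlorosuccinimide O=C1CCC(=O)N1Cl
Why: Negishi carboalumination (zirconium-catalysed) adds methyl and aluminium syn across the alkyne with methyl on the internal carbon, and chlorodealumination with retention fixes the (E)-chloroalkene (Cl cis to the methyl, trans to the chain).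

Step 2
Reactants: 3 (E)-4-chloro-3-methylbut-3-en-1-ol
Product: 4 (E)-1-chloro-4-iodo-2-methylbut-1-ene
Conditions: PPh3, I2, imidazole, CH2Cl2, 0 → 23 °C
Reagents that add atoms: iodine II
Why: Appel-type iodination converts the primary alcohol into the iodide by SN2 at C5 and leaves the chloroalkene untouched.

Step 3
Reactants: 5 methyl acetoacetate, 4 (E)-1-chloro-4-iodo-2-methylbut-1-ene
Product: 6 methyl (E)-2-acetyl-6-chloro-5-methylhex-5-enoate (racemic)
Conditions: K2CO3, acetone, 56 °C
Reagents that add atoms: none
Why: Acetoacetic ester alkylation, in which the stabilised enolate displaces the primary iodide (SN2) to form C5–C6; the new centre is enolisable and its configuration does not matter.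

Step 4
Reactants: 7 prenol (3-methylbut-2-en-1-ol)
Product: 8 (R)-2-bromo-3-chloro-3-methylbutan-1-ol
Conditions: NBS, ClTi(OiPr)3, chiral tridentate Schiff-base ligand (20 mol%), hexanes, −20 °C
Reagents that add atoms: N-bromosuccinimide O=C1CCC(=O)N1Br; chlorotitanium triisopropoxide CC(C)O[Ti](Cl)(OC(C)C)OC(C)C
Why: Titanium/Schiff-base catalysed enantioselective bromochlorination of an allylic alcohol, in which NBS forms the bromonium ion of the titanium-bound alkoxide, chloride is delivered anti from titanium to the distal tertiary carbon (C11), and the ligand sets C10.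

Step 5
Reactants: 8 (R)-2-bromo-3-chloro-3-methylbutan-1-ol
Product: 9 (R)-2-bromo-3-chloro-3-methylbutyl trifluoromethanesulfonate
Conditions: Tf2O, 2,6-lutidine, CH2Cl2, −78 °C
Reagents that add atoms: triflic anhydride O=S(=O)(OS(=O)(=O)C(F)(F)F)C(F)(F)F
Why: O-sulfonylation of the primary alcohol at low temperature with a hindered base activates C9 without displacing the neighbouring bromide, and C10 is not involved.

Step 6
Reactants: 6 methyl (E)-2-acetyl-6-chloro-5-methylhex-5-enoate, 9 (R)-2-bromo-3-chloro-3-methylbutyl trifluoromethanesulfonate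
Product: 11 methyl (6R)-6-bromo-7-chloro-2-[(E)-4-chloro-3-methylbut-3-en-1-yl]-7-methyl-3-oxooctanoate (C2 epimers), via dianion 10 (not isolated)
Conditions: LDA (2.1 equiv), THF, −78 → 0 °C; then 9, −78 → −30 °C; aq. NH4Cl
Reagents that add atoms: none
Why: Acetoacetate dianion γ-alkylation, in which the more nucleophilic terminal carbanion displaces the primary triflate (SN2 at C9) to form C8–C9 while C10 stays untouched.

Step 7
Reactants: 11 methyl (6R)-6-bromo-7-chloro-2-[(E)-4-chloro-3-methylbut-3-en-1-yl]-7-methyl-3-oxooctanoate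
Product: 12 methyl (1R,3R)-3-bromo-1-[(E)-4-chloro-3-methylbut-3-en-1-yl]-2,2-dimethyl-6-oxocyclohexane-1-carboxylate
Conditions: (CF3)2CHOH (0.02 M), 23 °C
Reagents that add atoms: none
Why: Stereospecific bromonium cyclization by solvolysis of a vicinal bromochloride: the solvent ionises C11–Cl with anchimeric help from the C10 bromine, and the hydrogen-bonded (Z)-enol carbon C6 opens the enantiopure bromonium ion at C11 through a chair with Br equatorial, which places the ester (C1) equatorial and cis to Br and the side chain axial at the new quaternary C6, while the chlorine-deactivated side-chain alkene does not compete.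

Step 8
Reactants: 12 methyl (1R,3R)-3-bromo-1-[(E)-4-chloro-3-methylbut-3-en-1-yl]-2,2-dimethyl-6-oxocyclohexane-1-carboxylate
Product: 13 (2S,4R)-4-bromo-2-[(E)-4-chloro-3-methylbut-3-en-1-yl]-2-(hydroxymethyl)-3,3-dimethylcyclohexan-1-ol (both C1 epimers)
Conditions: i-Bu2AlH (5 equiv), CH2Cl2, −78 → 0 °C; aq. potassium sodium tartrate
Reagents that add atoms: none
Why: Hydride reduction of both the ketone and the hindered ester (the secondary bromide and the chloroalkene are inert); the carbinol configuration is irrelevant because it is reoxidised.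

Step 9
Reactants: 13 (2S,4R)-4-bromo-2-[(E)-4-chloro-3-methylbut-3-en-1-yl]-2-(hydroxymethyl)-3,3-dimethylcyclohexan-1-ol
Product: 14 (1S,3R)-3-bromo-1-[(E)-4-chloro-3-methylbut-3-en-1-yl]-2,2-dimethyl-6-oxocyclohexane-1-carbaldehyde
Conditions: Dess–Martin periodinane, CH2Cl2, 0 → 23 °C
Reagents that add atoms: none
Why: Dess–Martin oxidation restores the C7 ketone and takes the neopentyl alcohol to the C1 aldehyde under non-basic conditions, so the non-enolisable keto aldehyde is not deformylated.

Step 10
Reactants: 14 (1S,3R)-3-bromo-1-[(E)-4-chloro-3-methylbut-3-en-1-yl]-2,2-dimethyl-6-oxocyclohexane-1-carbaldehyde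
Product: 15 N'-[(E)-[(1S,3R)-3-bromo-1-[(E)-4-chloro-3-methylbut-3-en-1-yl]-2,2-dimethyl-6-oxocyclohexyl]methylidene]-4-methylbenzenesulfonohydrazide
Conditions: TsNHNH2, MeOH, 23 °C
Reagents that add atoms: 4-methylbenzenesulfonohydrazide Cc1ccc(cc1)S(=O)(=O)NN
Why: Hydrazone condensation occurs at the aldehyde only, because the C7 ketone is flanked by the quaternary C6 and is far less electrophilic.

Step 11
Reactants: 15 N'-[(E)-[(1S,3R)-3-bromo-1-[(E)-4-chloro-3-methylbut-3-en-1-yl]-2,2-dimethyl-6-oxocyclohexyl]methylidene]-4-methylbenzenesulfonohydrazide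
Product: 18 (1R,2R,5S,6S,5'R)-5'-bromo-6-chloro-5,6',6'-trimethylspiro[bicyclo[3.1.0]hexane-2,1'-cyclohexan]-2'-one (exo chlorine; cyclopropane on the carbonyl side of the spiro carbon), via sodium salt 16 (not isolated), via diazoalkane 17 (not isolated)
Conditions: NaH, THF, 0 °C; then Cu(acac)2 (5 mol%), BnEt3NCl (10 mol%), 1,4-dioxane, 85 °C
Reagents that add atoms: none
Why: Base converts the tosylhydrazone into the diazoalkane (Bamford–Stevens), Cu(acac)2 turns it into a copper carbenoid at C1, and this adds in one concerted syn event to the (E)-C2=C3 chloroalkene; the closest known reaction type is the copper-mediated intramolecular cyclopropanation of alkenyl tosylhydrazone salts that gives bicyclo[3.1.0]hexanes. The cyclopropane closes by [2+1] addition, in which C1–C3 closes a five-membered ring in the exo sense and C1–C2 closes the six-membered perimeter C6–C1–C2–C3–C4–C5 of ring B in the endo sense. C2 and C3 are set stereospecifically by the alkene geometry, so the chlorine, cis to the C15 methyl in the alkene, ends exo on the cyclopropane, and C1 follows from the cis ring fusion. The face of the alkene is chosen by C6: the cyclopropane should form on the side of the flat C7 carbonyl and away from the C11 gem-dimethyl group, since the larger C6 substituent avoids eclipsing the new C1–C2 bond. The step needs cyclopropanation to beat 1,2-shift and C–H insertion, which the quaternary C6 (no hydrogen next to the carbenoid) and the five-membered reach to the alkene should secure, and it needs the carbenoid to ignore the ketone, which could only give a strained four-membered ylide.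

Step 12
Reactants: 18 (1R,2R,5S,6S,5'R)-5'-bromo-6-chloro-5,6',6'-trimethylspiro[bicyclo[3.1.0]hexane-2,1'-cyclohexan]-2'-one
Product: 19 (2S,3S,6R,10R)-3,10-dibromo-2-chloro-3,11,11-trimethylspiro[5.5]undecan-7-one
Conditions: HBr (anhydrous, 1.2 equiv), CH2Cl2, −40 → 0 °C
Reagents that add atoms: hydrogen bromide Br
Why: Markovnikov hydrobromination of a cyclopropane, in which the proton goes to C1, the bond distal to the chlorine-bearing C2 (C1–C3) breaks toward the tertiary C3, and bromide enters C3 with inversion inside the ion pair, so that Br ends anti to C1 and trans to Cl and ring B appears with Cl and Br equatorial and the C15 methyl axial.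

Step 13
Reactants: 19 (2S,3S,6R,10R)-3,10-dibromo-2-chloro-3,11,11-trimethylspiro[5.5]undecan-7-one
Product: 20 obtusane
Conditions: Cp2TiMe2 (3 equiv), toluene, 65 °C, dark
Reagents that add atoms: dimethyltitanocene C[Ti](C)(C1C=CC=C1)C1C=CC=C1
Why: Petasis methylenation, in which titanocene methylidene formed on warming converts the hindered, enolisable C7 ketone into the C14 methylene by [2+2] cycloaddition and cycloreversion under non-basic conditions that should spare the tertiary bromide.

**Compound list**

1 | but-3-yn-1-ol | C#CCCO | starting material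
2 | dimethyl[(E)-4-(dimethylalumanyloxy)-2-methylbut-1-en-1-yl]alumane (alkenylalane) | C[Al](C)/C=C(C)/CCO[Al](C)C | intermediate
3 | (E)-4-chloro-3-methylbut-3-en-1-ol | OCC/C(C)=C/Cl | intermediate
4 | (E)-1-chloro-4-iodo-2-methylbut-1-ene | ICC/C(C)=C/Cl | intermediate
5 | methyl acetoacetate | COC(=O)CC(C)=O | starting material
6 | methyl (E)-2-acetyl-6-chloro-5-methylhex-5-enoate (racemic) | COC(=O)C(CC/C(C)=C/Cl)C(C)=O | intermediate
7 | prenol (3-methylbut-2-en-1-ol) | CC(C)=CCO | starting material
8 | (R)-2-bromo-3-chloro-3-methylbutan-1-ol | OC[C@@H](Br)C(C)(C)Cl | intermediate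
9 | (R)-2-bromo-3-chloro-3-methylbutyl trifluoromethanesulfonate | O=S(=O)(OC[C@@H](Br)C(C)(C)Cl)C(F)(F)F | intermediate
10 | dilithium dianion of 6 | [Li+].[Li+].[CH2-]C(=O)[C-](CC/C(C)=C/Cl)C(=O)OC | intermediate
11 | methyl (6R)-6-bromo-7-chloro-2-[(E)-4-chloro-3-methylbut-3-en-1-yl]-7-methyl-3-oxooctanoate (C2 epimers) | COC(=O)C(CC/C(C)=C/Cl)C(=O)CC[C@@H](Br)C(C)(C)Cl | intermediate
12 | methyl (1R,3R)-3-bromo-1-[(E)-4-chloro-3-methylbut-3-en-1-yl]-2,2-dimethyl-6-oxocyclohexane-1-carboxylate (ester cis to Br) | O=C1CC[C@@H](Br)C(C)(C)[C@]1(C(=O)OC)CC/C(C)=C/Cl | intermediate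
13 | (2S,4R)-4-bromo-2-[(E)-4-chloro-3-methylbut-3-en-1-yl]-2-(hydroxymethyl)-3,3-dimethylcyclohexan-1-ol (both C1 epimers) | OC1CC[C@@H](Br)C(C)(C)[C@]1(CO)CC/C(C)=C/Cl | intermediate
14 | (1S,3R)-3-bromo-1-[(E)-4-chloro-3-methylbut-3-en-1-yl]-2,2-dimethyl-6-oxocyclohexane-1-carbaldehyde | O=C1CC[C@@H](Br)C(C)(C)[C@]1(C=O)CC/C(C)=C/Cl | intermediate
15 | N'-[(E)-[(1S,3R)-3-bromo-1-[(E)-4-chloro-3-methylbut-3-en-1-yl]-2,2-dimethyl-6-oxocyclohexyl]methylidene]-4-methylbenzenesulfonohydrazide | O=C1CC[C@@H](Br)C(C)(C)[C@]1(/C=N/NS(=O)(=O)c2ccc(C)cc2)CC/C(C)=C/Cl | intermediate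
16 | sodium salt of 15 | [Na+].O=C1CC[C@@H](Br)C(C)(C)[C@]1(/C=N/[N-]S(=O)(=O)c2ccc(C)cc2)CC/C(C)=C/Cl | intermediate
17 | (2S,4R)-4-bromo-2-[(E)-4-chloro-3-methylbut-3-en-1-yl]-2-(diazomethyl)-3,3-dimethylcyclohexan-1-one | O=C1CC[C@@H](Br)C(C)(C)[C@]1(C=[N+]=[N-])CC/C(C)=C/Cl | intermediate
18 | (1R,2R,5S,6S,5'R)-5'-bromo-6-chloro-5,6',6'-trimethylspiro[bicyclo[3.1.0]hexane-2,1'-cyclohexan]-2'-one (exo chlorine cis to the bridgehead methyl; cyclopropane on the carbonyl side of the spiro carbon) | O=C1CC[C@@H](Br)C(C)(C)[C@]12CC[C@]3(C)[C@@H](Cl)[C@H]23 | intermediate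
19 | (2S,3S,6R,10R)-3,10-dibromo-2-chloro-3,11,11-trimethylspiro[5.5]undecan-7-one (chamigrane numbering) | O=C1CC[C@@H](Br)C(C)(C)[C@]12CC[C@](C)(Br)[C@@H](Cl)C2 | intermediate
20 | obtusane, (2S,3S,6S,10R)-3,10-dibromo-2-chloro-3,11,11-trimethyl-7-methylidenespiro[5.5]undecane (chamigrane numbering) | C=C1CC[C@@H](Br)C(C)(C)[C@]12CC[C@](C)(Br)[C@@H](Cl)C2 | target

**Step count and risks**

Total step count: 13. Longest linear sequence: 11 steps (steps 1, 2, 3, 6, 7, 8, 9, 10, 11, 12, 13).

The three steps most likely to fail are, in this order, step 11, step 12 and step 7.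

For step 11, the carbenoid may dimerise or insert into C–H bonds faster than it adds to the electron-poor chloroalkene, or it may add with poor facial selectivity with respect to C6. The fallback sets out from hydrazone 15. Its sodium salt 16 is heated without copper (1,4-dioxane, 85 °C), so that diazoalkane 17 is trapped by the chloroalkene as a 1,3-dipole through the same five-membered tether (C1 to C3, terminal nitrogen to C2, syn). This should give the tricyclic 1-pyrazoline F4. Irradiation of the 1-pyrazoline F4 (300 nm, pentane, −20 °C) should then extrude dinitrogen and close C1–C2 with retention, which comes back to the route at 18.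

For step 12, protonation may break a peripheral cyclopropane bond, or the C3 cation may escape the ion pair so that bromide enters from both faces. The fallback sets out from 18 and delivers oxygen first. CF3CO2H (CH2Cl2, 0 °C) should open the C1–C3 bond, with invertive addition of the carboxylic acid at C3, to give (2S,3S,6R,10R)-10-bromo-2-chloro-3,11,11-trimethyl-7-oxospiro[5.5]undecan-3-yl trifluoroacetate F5. NaHCO3 in MeOH should free (2S,3S,6R,10R)-10-bromo-2-chloro-3-hydroxy-3,11,11-trimethylspiro[5.5]undecan-7-one F6. SOBr2 (Et2O, −20 °C) converts it into the bromosulfite F7, which should collapse with retention by internal return (SNi) and so come back to the route at 19.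

For step 7, the enol oxygen may cyclise instead of carbon, or C–C closure at the fully substituted enol carbon may be too slow. The fallback closes ring A before the side chain is present. It sets out from methyl acetoacetate 5, triflate 9 and iodide 4. Compound 5 is converted with LDA (2 equiv) into the dilithium dianion of methyl acetoacetate F1 and alkylated at the terminal carbon with 9 to give methyl (6R)-6-bromo-7-chloro-7-methyl-3-oxooctanoate F2. Solvolysis in (CF3)2CHOH should then give methyl (3R)-3-bromo-2,2-dimethyl-6-oxocyclohexane-1-carboxylate F3. C-alkylation of F3 with 4 (Cs2CO3, DMF) should occur by axial entry anti to the axial C11 methyl and trans to Br, which comes back to the route at 12.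

Further compounds
F1 | step 7 | dilithium dianion of methyl acetoacetate | [Li+].[Li+].[CH2-]C(=O)[CH-]C(=O)OC
F2 | step 7 | methyl (6R)-6-bromo-7-chloro-7-methyl-3-oxooctanoate | COC(=O)CC(=O)CC[C@@H](Br)C(C)(C)Cl
F3 | step 7 | methyl (3R)-3-bromo-2,2-dimethyl-6-oxocyclohexane-1-carboxylate (C1 epimers and enol) | COC(=O)C1C(=O)CC[C@@H](Br)C1(C)C
F4 | step 11 | tricyclic 1-pyrazoline (C1–N=N–C2 bridge in place of the C1–C2 bond of 18, same configuration at C1, C2, C3, C6 and C10) | O=C1CC[C@@H](Br)C(C)(C)[C@]12CC[C@]3(C)[C@@H](Cl)N=N[C@H]23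
F5 | step 12 | (2S,3S,6R,10R)-10-bromo-2-chloro-3,11,11-trimethyl-7-oxospiro[5.5]undecan-3-yl trifluoroacetate | O=C1CC[C@@H](Br)C(C)(C)[C@]12CC[C@](C)(OC(=O)C(F)(F)F)[C@@H](Cl)C2
F6 | step 12 | (2S,3S,6R,10R)-10-bromo-2-chloro-3-hydroxy-3,11,11-trimethylspiro[5.5]undecan-7-one | O=C1CC[C@@H](Br)C(C)(C)[C@]12CC[C@](C)(O)[C@@H](Cl)C2
F7 | step 12 | bromosulfite of F6 | O=C1CC[C@@H](Br)C(C)(C)[C@]12CC[C@](C)(OS(=O)Br)[C@@H](Cl)C2
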